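**Retrosynthetic overview**

1. Target 21 ⇐ methanolysis of the aryl δ-lactone 20 (C7–O acyl bond) ⇐ lactol 19 ⇐ catalyst-controlled Michael addition/hemiacetalisation of (E)-hex-2-enal at C8/C7–OH of chromanone 17, which sets the benzylic S centre.
2. Pyranone ring of 16/17 (O1, C2, C3, C4, C4a, C8a) ⇐ two-atom ring expansion of the four-membered lactone 14 (O1, C2, C3, C4) by insertion of the aryne carbons C4a≡C8a (from silyl triflate 10) into its acyl C4–O1 bond.
3. Enabling feature: O1 and the C4 acyl carbon sit on adjacent arene carbons (C8a, C4a), so O1–C2–C3–C4(=O) is exactly a β-lactone, and the C5 oxygen next to C4a polarises the aryne. C3 is α to the C4 ketone and trans is thermodynamic, so only C2 (chiral pool, never touched) must be controlled.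
4. 10 ⇐ C2v-symmetric phenol 6 ⇐ resorcinol bis-MOM ether (directed metalation/prenylation, then steric C–H borylation/oxidation); the symmetry removes every regiochemical choice on the arene.
5. Ring order: arene (purchased) → pyranone ring by ring expansion (step 9) → temporary lactol/lactone ring (steps 11 and 12), opened in step 13.

Key step: step 9

Remark: atoms are numbered as in chroman-4-one (O1, C2, C3, C4, C4a, C5 to C8, C8a) throughout, also in precursors; (2S,3S) is the trans-2,3-dimethyl arrangement.

**Route**

Step 1
Reactants: 1 resorcinol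
Product: 2 1,3-bis(methoxymethoxy)benzene
Conditions: MOMCl (2.4 equiv), i-Pr2NEt, CH2Cl2, 0 °C → rt
Reagents that add atoms: chloromethyl methyl ether, COCCl
Why: Double Williamson-type O-alkylation gives the bis-acetal, chosen because MOM ethers direct the next lithiation and later leave under mild acid; no stereocentre is formed.

Step 2
Reactants: 2 1,3-bis(methoxymethoxy)benzene; 3 1-bromo-3-methylbut-2-ene (prenyl bromide)
Product: 4 1,3-bis(methoxymethoxy)-2-(3-methylbut-2-en-1-yl)benzene
Conditions: n-BuLi, THF, 0 °C → rt; CuBr·SMe2 (10 mol%); 3, −78 °C → rt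
Reagents that add atoms: none
Why: Directed ortho-metalation: the two MOM-oxy groups jointly direct lithiation to the carbon between them, and the aryl copper species is alkylated by prenyl bromide at its primary carbon (SN2, no allylic transposition); no stereocentre.

Step 3
Reactants: 4 1,3-bis(methoxymethoxy)-2-(3-methylbut-2-en-1-yl)benzene
Product: 6 3,5-bis(methoxymethoxy)-4-(3-methylbut-2-en-1-yl)phenol, via arylboronate 5 (not isolated)
Conditions: B2pin2, [Ir(OMe)(cod)]2 (1.5 mol%), 4,4′-di-tert-butyl-2,2′-bipyridine (3 mol%), THF, 80 °C; then NaOH, 30% H2O2, THF/H2O, 0 °C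
Reagents that add atoms: bis(pinacolato)diboron, CC1(C)OB(OC1(C)C)B1OC(C)(C)C(C)(C)O1 (boryl group of 5); hydrogen peroxide, OO (phenol oxygen of 6)
Why: Sterically governed iridium-catalysed aromatic C–H borylation should occur only at the one C–H without an ortho substituent (para to the prenyl group), and basic peroxide oxidation of the C–B bond (1,2-aryl shift to oxygen) should give the C2v-symmetric phenol without touching the trisubstituted alkene; no stereocentre.

Step 4
Reactants: 6 3,5-bis(methoxymethoxy)-4-(3-methylbut-2-en-1-yl)phenol
Product: 7 2-bromo-3,5-bis(methoxymethoxy)-4-(3-methylbut-2-en-1-yl)phenol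
Conditions: NBS (1.0 equiv), CH2Cl2, −78 °C
Reagents that add atoms: N-bromosuccinimide, O=C1CCC(=O)N1Br
Why: Electrophilic aromatic bromination of the strongly activated phenol at one of its two equivalent ortho positions (symmetry makes the site unambiguous; low temperature and one equivalent are meant to limit dibromination and spare the alkene); no stereocentre.

Step 5
Reactants: 7 2-bromo-3,5-bis(methoxymethoxy)-4-(3-methylbut-2-en-1-yl)phenol
Product: 10 3,5-bis(methoxymethoxy)-4-(3-methylbut-2-en-1-yl)-2-(trimethylsilyl)phenyl trifluoromethanesulfonate, via aryl silyl ether 8 (not isolated), via lithium silylphenolate 9 (not isolated)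
Conditions: (Me3Si)2NH, THF, 65 °C, then evaporate; n-BuLi, THF, −78 °C; Tf2O, −78 → 0 °C
Reagents that add atoms: hexamethyldisilazane, C[Si](C)(C)N[Si](C)(C)C; trifluoromethanesulfonic anhydride, O=S(=O)(OS(=O)(=O)C(F)(F)F)C(F)(F)F
Why: O-silylation, bromine–lithium exchange and the anionic 1,3 O→C silyl shift (retro-Brook rearrangement) move the silyl group to carbon, and the liberated phenoxide is triflated in the same flask, the standard route to an ortho-silylaryl triflate; no stereocentre.

Step 6
Reactants: 11 ethyl (S)-3-hydroxybutanoate
Product: 12 ethyl (2S,3S)-3-hydroxy-2-methylbutanoate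
Conditions: LiN(iPr)2 (2.2 equiv), THF, −50 → −20 °C; MeI, −78 → 0 °C
Reagents that add atoms: iodomethane, CI
Why: Fráter–Seebach alkylation: the lithium-chelated alkoxide enolate is methylated on the face opposite the C3 methyl group, giving the anti (2S,3S) ester while the S carbinol centre from the chiral pool is untouched (a minor syn epimer is harmless because this carbon becomes the epimerisable C3 of the chromanone).

Step 7
Reactants: 12 ethyl (2S,3S)-3-hydroxy-2-methylbutanoate
Product: 13 (2S,3S)-3-hydroxy-2-methylbutanoic acid
Conditions: LiOH, THF/H2O, 0 °C → rt; then aq. HCl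
Reagents that add atoms: lithium hydroxide, [Li+].[OH-]
Why: Saponification of the ethyl ester under mild conditions that leave the carbinol centre untouched.

Step 8
Reactants: 13 (2S,3S)-3-hydroxy-2-methylbutanoic acid
Product: 14 (3S,4S)-3,4-dimethyloxetan-2-one (trans)
Conditions: PhSO2Cl, pyridine, 0 °C
Reagents that add atoms: none
Why: β-Lactonisation by carboxyl activation: the mixed carboxylic–sulfonic anhydride is attacked by the hydroxyl oxygen (4-exo-trig), so the carbinol C–O bond is not broken and the anti acid should give the trans lactone with retention at both centres.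

Step 9
Reactants: 10 3,5-bis(methoxymethoxy)-4-(3-methylbut-2-en-1-yl)-2-(trimethylsilyl)phenyl trifluoromethanesulfonate; 14 (3S,4S)-3,4-dimethyloxetan-2-one
Product: 16 (2S,3S)-5,7-bis(methoxymethoxy)-2,3-dimethyl-6-(3-methylbut-2-en-1-yl)chroman-4-one, via aryne 15 (not isolated)
Conditions: anhydrous CsF (3 equiv), 14 (5 equiv), MeCN, 25 → 45 °C, slow addition of 10
Reagents that add atoms: none
Why: Proposed new method: fluoride-induced 1,2-elimination of 10 gives aryne 15, the ether-like ring oxygen O1 of the strained β-lactone (weak ester resonance in the four-membered ring) adds to C8a, the aryl anion formed at C4a attacks the adjacent acyl carbon C4, and the resulting bicyclic oxonium alkoxide collapses by cleaving the original O1–C4 bond, so that C8a and C4a are inserted into the acyl C–O bond. The closest known reaction types are the σ-insertion of arynes into the N–C(=O) bond of amides and cyclic ureas (two-atom ring expansion), aryne insertion into a C–O bond of epoxides, and the C–O insertion of carboxylic acids into arynes that gives ortho-hydroxyaryl ketones. The pyranone ring is thus formed by ring expansion of the oxetanone and not by cyclisation of a chain; the only closure is the transient 4-exo-trig attack of C4a on C4, and release of the lactone strain drives the fragmentation. C2 and C3 are carried over from C4 and C3 of 14 with retention because no bond to either carbon is made or broken, and C3, being α to the new ketone, can in any case only drift to the favoured trans arrangement, so a C3-epimeric lactone would converge on the same product. The step needs O-attack at C8a and C-attack at C4a, which the inductive, aryne-distorting effect of the C5 MOM-oxy group next to C4a should secure (C8 is unsubstituted, so sterics agree), and it needs the ring oxygen to react in preference to the lactone carbonyl oxygen and to the prenyl group of a second molecule (ene reaction), which excess 14 and slow release of the aryne are meant to secure.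

Step 10
Reactants: 16 (2S,3S)-5,7-bis(methoxymethoxy)-2,3-dimethyl-6-(3-methylbut-2-en-1-yl)chroman-4-one
Product: 17 (2S,3S)-5,7-dihydroxy-2,3-dimethyl-6-(3-methylbut-2-en-1-yl)chroman-4-one
Conditions: 3 M HCl, MeOH, 40 °C
Reagents that add atoms: none
Why: Acid-catalysed acetal exchange with methanol removes both MOM groups under conditions mild enough that the prenyl group should not cyclise onto the neighbouring phenols; C2 is untouched and C3 can only drift to the favoured trans arrangement.

Step 11
Reactants: 17 (2S,3S)-5,7-dihydroxy-2,3-dimethyl-6-(3-methylbut-2-en-1-yl)chroman-4-one; 18 (E)-hex-2-enal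
Product: 19 (2S,3S,10S)-5,8-dihydroxy-2,3-dimethyl-6-(3-methylbut-2-en-1-yl)-10-propyl-2,3,9,10-tetrahydro-4H,8H-pyrano[2,3-f]chromen-4-one (lactol, mixture of anomers at the hemiacetal carbon)
Conditions: (R)-2-[diphenyl(trimethylsilyloxy)methyl]pyrrolidine (20 mol%), PhCO2H (20 mol%), toluene, 0 °C → rt
Reagents that add atoms: none
Why: Iminium-ion-catalysed Friedel–Crafts-type Michael addition followed by hemiacetalisation (known for electron-rich phenols and cyclic vinylogous acids with enals): C8, the only free arene carbon, adds to the β-carbon of the E-iminium ion on the Si face left open by the (R)-catalyst, which is expected to set the benzylic S centre under catalyst control, and the C7 hydroxyl closes the six-membered lactol.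

Step 12
Reactants: 19 lactol
Product: 20 (2S,3S,10S)-5-hydroxy-2,3-dimethyl-6-(3-methylbut-2-en-1-yl)-10-propyl-2,3,9,10-tetrahydro-4H,8H-pyrano[2,3-f]chromene-4,8-dione (aryl δ-lactone between the C7 oxygen and the hexanoyl chain at C8)
Conditions: Pr4N[RuO4] (5 mol%), N-methylmorpholine N-oxide, 4 Å molecular sieves, CH2Cl2, rt
Reagents that add atoms: none
Why: Ley–Griffith oxidation of the lactol to the lactone; the hydrogen-bonded C5 phenol, the alkene and the three stereocentres should not be affected.

Step 13
Reactants: 20 aryl δ-lactone
Product: 21 methyl (3S)-3-[(2S,3S)-5,7-dihydroxy-2,3-dimethyl-6-(3-methylbut-2-en-1-yl)-4-oxochroman-8-yl]hexanoate (CNP0068017.3)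
Conditions: MeOH, Et3N (2 equiv), 0 °C → rt; dilute citric acid work-up
Reagents that add atoms: methanol, CO
Why: Base-catalysed transesterification of the activated aryl lactone, driven by release of the acidic C7 phenol para to the ketone, should give the methyl ester and the free C7–OH, while the amine equilibrates any cis-2,3 material to the thermodynamically preferred trans (2S,3S) chromanone by enolisation at C3.

**Compound list**

1 | resorcinol (benzene-1,3-diol) | Oc1cccc(O)c1 | starting material
2 | 1,3-bis(methoxymethoxy)benzene | COCOc1cccc(OCOC)c1 | intermediate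
3 | 1-bromo-3-methylbut-2-ene (prenyl bromide) | CC(C)=CCBr | starting material
4 | 1,3-bis(methoxymethoxy)-2-(3-methylbut-2-en-1-yl)benzene | COCOc1cccc(OCOC)c1CC=C(C)C | intermediate
5 | 2-[3,5-bis(methoxymethoxy)-4-(3-methylbut-2-en-1-yl)phenyl]-4,4,5,5-tetramethyl-1,3,2-dioxaborolane (formed in situ) | COCOc1cc(B2OC(C)(C)C(C)(C)O2)cc(OCOC)c1CC=C(C)C | intermediate
6 | 3,5-bis(methoxymethoxy)-4-(3-methylbut-2-en-1-yl)phenol | COCOc1cc(O)cc(OCOC)c1CC=C(C)C | intermediate
7 | 2-bromo-3,5-bis(methoxymethoxy)-4-(3-methylbut-2-en-1-yl)phenol | COCOc1cc(O)c(Br)c(OCOC)c1CC=C(C)C | intermediate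
8 | [2-bromo-3,5-bis(methoxymethoxy)-4-(3-methylbut-2-en-1-yl)phenoxy]trimethylsilane (formed in situ) | COCOc1cc(O[Si](C)(C)C)c(Br)c(OCOC)c1CC=C(C)C | intermediate
9 | lithium 3,5-bis(methoxymethoxy)-4-(3-methylbut-2-en-1-yl)-2-(trimethylsilyl)phenolate (formed in situ) | [Li+].[O-]c1cc(OCOC)c(CC=C(C)C)c(OCOC)c1[Si](C)(C)C | intermediate
10 | 3,5-bis(methoxymethoxy)-4-(3-methylbut-2-en-1-yl)-2-(trimethylsilyl)phenyl trifluoromethanesulfonate | COCOc1cc(OS(=O)(=O)C(F)(F)F)c([Si](C)(C)C)c(OCOC)c1CC=C(C)C | intermediate
11 | ethyl (S)-3-hydroxybutanoate | CCOC(=O)C[C@H](C)O | starting material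
12 | ethyl (2S,3S)-3-hydroxy-2-methylbutanoate | CCOC(=O)[C@@H](C)[C@H](C)O | intermediate
13 | (2S,3S)-3-hydroxy-2-methylbutanoic acid | OC(=O)[C@@H](C)[C@H](C)O | intermediate
14 | (3S,4S)-3,4-dimethyloxetan-2-one (trans) | O=C1O[C@@H](C)[C@@H]1C | intermediate
15 | 3,5-bis(methoxymethoxy)-4-(3-methylbut-2-en-1-yl)benzyne (aryne, formed in situ) | COCOC1=CC#CC(OCOC)=C1CC=C(C)C | intermediate
16 | (2S,3S)-5,7-bis(methoxymethoxy)-2,3-dimethyl-6-(3-methylbut-2-en-1-yl)chroman-4-one | O=C1c2c(OCOC)c(CC=C(C)C)c(OCOC)cc2O[C@@H](C)[C@@H]1C | intermediate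
17 | (2S,3S)-5,7-dihydroxy-2,3-dimethyl-6-(3-methylbut-2-en-1-yl)chroman-4-one | O=C1c2c(O)c(CC=C(C)C)c(O)cc2O[C@@H](C)[C@@H]1C | intermediate
18 | (E)-hex-2-enal | CCC/C=C/C=O | starting material
19 | (2S,3S,10S)-5,8-dihydroxy-2,3-dimethyl-6-(3-methylbut-2-en-1-yl)-10-propyl-2,3,9,10-tetrahydro-4H,8H-pyrano[2,3-f]chromen-4-one (lactol, both anomers) | O=C1c2c(O)c(CC=C(C)C)c3OC(O)C[C@H](CCC)c3c2O[C@@H](C)[C@@H]1C | intermediate
20 | (2S,3S,10S)-5-hydroxy-2,3-dimethyl-6-(3-methylbut-2-en-1-yl)-10-propyl-2,3,9,10-tetrahydro-4H,8H-pyrano[2,3-f]chromene-4,8-dione | O=C1c2c(O)c(CC=C(C)C)c3OC(=O)C[C@H](CCC)c3c2O[C@@H](C)[C@@H]1C | intermediate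
21 | methyl (3S)-3-[(2S,3S)-5,7-dihydroxy-2,3-dimethyl-6-(3-methylbut-2-en-1-yl)-4-oxochroman-8-yl]hexanoate | CCC[C@@H](CC(=O)OC)c1c(O)c(CC=C(C)C)c(O)c2c1O[C@@H](C)[C@H](C)C2=O | target

**Step count**

Total steps: 13. Longest linear sequence: 10 steps (steps 1 to 5 and 9 to 13, from resorcinol 1); the lactone branch (steps 6 to 8) joins at step 9.

**Steps most likely to fail**

Step 9 (proposed new method). The aryne may be intercepted by the carbonyl oxygen of the lactone, by fluoride-initiated ring-opening of the lactone, or by an intermolecular ene reaction with a prenyl group before the ring oxygen adds, so that no insertion takes place. The fallback uses known chemistry and sets out from bromophenol 7. Deprotonation with NaH and bromine–lithium exchange with t-BuLi (THF, −78 °C) should give the phenoxide aryllithium. It is acylated by commercial (R)-4-methyloxetan-2-one (acylative ring opening of a lactone by an organolithium) to give (R)-3-hydroxy-1-[2-hydroxy-4,6-bis(methoxymethoxy)-5-(3-methylbut-2-en-1-yl)phenyl]butan-1-one F1. Mitsunobu etherification (PPh3, DIAD, THF, 0 °C) then closes the pyranone ring with inversion at the carbinol carbon to (S)-5,7-bis(methoxymethoxy)-2-methyl-6-(3-methylbut-2-en-1-yl)chroman-4-one F2. Enolate methylation (LiN(iPr)2, THF, −78 °C; MeI) trans to the C2 methyl group returns to the route at 16.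

Step 11. The acyl-deactivated arene may be too weak a nucleophile for the iminium ion, addition through oxygen may compete, or the catalyst may not override the substrate in the facial selection. The fallback sets out from 17 and 18 and changes the activation mode to oxidative N-heterocyclic carbene catalysis: chiral aminoindanol-derived triazolium salt (the enantiomer predicted by the established model to give the S centre), DBU, 3,3′,5,5′-tetra-tert-butyl-4,4′-diphenoquinone, toluene, rt. The α,β-unsaturated acyl azolium formed from 18 takes up C8 of the phenol in a Michael-type step and acylates the C7 oxygen, which should give lactone 20 directly. The route is rejoined at 20; lactol 19 and step 12 are bypassed and no new compound is made.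

Step 4. Bromination may go on to the second ortho position or add across the prenyl double bond. The fallback sets out from phenol 6 and installs silicon by carbamate-directed ortho-metalation instead of through a bromide. Isopropyl isocyanate with Et3N (CH2Cl2, rt) gives 3,5-bis(methoxymethoxy)-4-(3-methylbut-2-en-1-yl)phenyl isopropylcarbamate F3. In situ N-silylation (TBSOTf, TMEDA), ortho-lithiation (n-BuLi, TMEDA, Et2O, −78 °C) and quenching with Me3SiCl give 3,5-bis(methoxymethoxy)-4-(3-methylbut-2-en-1-yl)-2-(trimethylsilyl)phenyl isopropylcarbamate F4. Carbamate cleavage and triflation in one flask (DBU, Et2NH, MeCN, 40 °C; then PhNTf2) return to the route at silyl triflate 10, bypassing 7, 8 and 9.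

**Further compounds**

F1 | step 9 | (R)-3-hydroxy-1-[2-hydroxy-4,6-bis(methoxymethoxy)-5-(3-methylbut-2-en-1-yl)phenyl]butan-1-one | C[C@@H](O)CC(=O)c1c(O)cc(OCOC)c(CC=C(C)C)c1OCOC
F2 | step 9 | (S)-5,7-bis(methoxymethoxy)-2-methyl-6-(3-methylbut-2-en-1-yl)chroman-4-one | O=C1C[C@H](C)Oc2cc(OCOC)c(CC=C(C)C)c(OCOC)c12
F0 | step 11 | none | none
F3 | step 4 | 3,5-bis(methoxymethoxy)-4-(3-methylbut-2-en-1-yl)phenyl isopropylcarbamate | CC(C)NC(=O)Oc1cc(OCOC)c(CC=C(C)C)c(OCOC)c1
F4 | step 4 | 3,5-bis(methoxymethoxy)-4-(3-methylbut-2-en-1-yl)-2-(trimethylsilyl)phenyl isopropylcarbamate | CC(C)NC(=O)Oc1cc(OCOC)c(CC=C(C)C)c(OCOC)c1[Si](C)(C)C
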